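Ring C is cut at O1–C2 and C2–C3. The feature used is that C2 is bonded both to O1 of ring A and to C3, while C3 is separated from ring A only by C4. A ring-A resorcinol whose C4 side chain ends in an (E)-allylsilane can therefore take up the formyl carbon of a ring-B aldehyde between its oxygen and its γ-carbon. This single operation forms both bonds, closes ring C and sets C2 and C3 from the C4 centre. It leaves a C3 vinyl group as the isopropyl precursor. The precursor is (S)-allylsilane diol 17, activated in situ as its bis(trimethylsilyl) ether. C4 stems from a sparteine-mediated lithiation–borylation.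

Key step: step 9

Remark on the chemistry: flavan numbering is used (O1, C2–C4, C4a, C5–C8, C8a; ring B primed); CIP analysis of the target gives (2R,3R,4S), i.e. 2,3-trans and 3,4-cis; C3′ and C5′ are equivalent by rotation until the first formyl group is in place; (–)-sparteine and all compounds marked as starting materials are assumed to be purchased.

Step 1
Reactants: 1 5-methoxyresorcinol
Product: 2 1-methoxy-3,5-bis(methoxymethoxy)benzene
Conditions: MOMCl, i-Pr2NEt, CH2Cl2, 0 °C → rt
Reagents that add atoms: chloromethyl methyl ether, COCCl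
Why: O-alkylation of both phenols (MOM protection) with an amine base avoids C-alkylation of the electron-rich ring and installs the two chelating groups that direct step 2.

Step 2
Reactants: 2 1-methoxy-3,5-bis(methoxymethoxy)benzene
Product: 4 pinacol boronate 2-[4-methoxy-2,6-bis(methoxymethoxy)phenyl]-4,4,5,5-tetramethyl-1,3,2-dioxaborolane, via aryllithium 3 (not isolated)
Conditions: n-BuLi, THF, 0 °C → rt; i-PrOBpin, −78 °C → rt
Reagents that add atoms: 2-isopropoxy-4,4,5,5-tetramethyl-1,3,2-dioxaborolane, CC(C)OB1OC(C)(C)C(C)(C)O1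
Why: Directed ortho-metalation occurs at the C–H flanked by the two chelating OMOM groups, which co-operate and outrank OMe as directors, and aryllithium 3 is trapped by borate exchange.

Step 3
Reactants: 5 2,4,6-triisopropylbenzoic acid; 6 1-bromo-3-methylbutane
Product: 7 3-methylbutyl 2,4,6-triisopropylbenzoate
Conditions: K2CO3, DMF, 60 °C
Reagents that add atoms: none
Why: SN2 alkylation of the carboxylate at a primary bromide sidesteps acylation at the hindered carbonyl and gives the bulky benzoate that acts as directing group and leaving group in step 4.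

Step 4
Reactants: 7 3-methylbutyl 2,4,6-triisopropylbenzoate; 4 pinacol boronate
Product: 10 benzylic boronic ester 2-[(1R)-1-[4-methoxy-2,6-bis(methoxymethoxy)phenyl]-3-methylbutyl]-4,4,5,5-tetramethyl-1,3,2-dioxaborolane, via lithiated benzoate 8 (not isolated), via boronate complex 9 (not isolated)
Conditions: s-BuLi, (–)-sparteine, Et2O, −78 °C; 4, −78 °C; then reflux
Reagents that add atoms: none
Why: Sparteine-mediated asymmetric deprotonation removes the pro-S hydrogen next to oxygen to give configurationally stable (S)-8, boron is taken up with retention (9), and the Matteson-type 1,2-metallate shift of the aryl group expels the benzoate with inversion, so the future C4 centre is set by the chiral diamine (lithiation–borylation).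

Step 5
Reactants: 10 benzylic boronic ester; 11 vinylmagnesium bromide
Product: 14 alkene 5-methoxy-1,3-bis(methoxymethoxy)-2-[(3S)-5-methylhex-1-en-3-yl]benzene, via vinyl boronate 12 (not isolated), via iodo boronic ester 13 (not isolated)
Conditions: 11, THF, rt; I2, THF, −78 °C; NaOMe, MeOH, −78 °C → rt
Reagents that add atoms: none
Why: Zweifel olefination, in which iodine activates vinyl boronate 12, the benzylic carbon migrates from boron to carbon with retention, and methoxide-induced anti elimination from 13 releases the terminal alkene, the boronate consuming iodine at −78 °C much faster than the alkoxyarene does.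

Step 6
Reactants: 14 alkene
Product: 15 5-methoxy-2-[(3S)-5-methylhex-1-en-3-yl]benzene-1,3-diol
Conditions: cat. HCl, MeOH, 45 °C
Reagents that add atoms: none
Why: Acid-catalysed acetal exchange with methanol removes both MOM groups before silicon is introduced, because an allylsilane would not survive this acid, whereas the monosubstituted alkene and the C4 centre are inert to it.

Step 7
Reactants: 15 resorcinol alkene; 16 allyltrimethylsilane
Product: 17 5-methoxy-2-[(2E,4S)-6-methyl-1-(trimethylsilyl)hept-2-en-4-yl]benzene-1,3-diol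
Conditions: 16 (excess), Hoveyda–Grubbs II (cat.), 1,4-benzoquinone (cat.), CH2Cl2, 40 °C
Reagents that add atoms: none
Why: Olefin cross-metathesis between a hindered, allylically branched alkene and an excess of an unhindered allylsilane favours the cross product and, being reversible, the (E)-alkene, phenols are tolerated, benzoquinone suppresses ruthenium hydride isomerisation that would endanger C4, and any (Z)-isomer, which would feed the 3,4-trans series in step 9, is removed by chromatography.

Step 8
Reactants: 18 1,3,5-tris(benzyloxy)benzene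
Product: 20 2,4,6-tris(benzyloxy)benzaldehyde, via iminium chloride 19 (not isolated)
Conditions: POCl3, DMF, 0 °C → rt; aq. NaOAc
Reagents that add atoms: N,N-dimethylformamide, CN(C)C=O; water, O
Why: Vilsmeier–Haack formylation of a 1,3,5-trialkoxybenzene stops after one formyl group because iminium salt 19 deactivates the ring.

Step 9
Reactants: 17 allylsilane diol; 20 2,4,6-tris(benzyloxy)benzaldehyde
Product: 24 vinyl flavan (2R,3R,4S)-3-ethenyl-7-methoxy-4-(2-methylpropyl)-2-[2,4,6-tris(benzyloxy)phenyl]chroman-5-ol, via bis(trimethylsilyl) ether 21 (not isolated), via oxocarbenium triflate 22 (not isolated), via 5-O-silyl flavan 23 (not isolated)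
Conditions: (Me3Si)2NH, cat. Me3SiCl, CH2Cl2, 40 °C, evaporate; 20, TMSOTf (0.3 equiv), 2,6-di-tert-butyl-4-methylpyridine (0.1 equiv), CH2Cl2, −78 → −30 °C; K2CO3, MeOH, 0 °C
Reagents that add atoms: none
Why: Proposed new method: TMSOTf silylates aldehyde 20, one of the two rotationally equivalent silyl ether oxygens of 21 adds, loss of hexamethyldisiloxane gives the ring-B-stabilised (E)-aryloxycarbenium ion 22 (O1–C2), and the γ-carbon of the allylsilane attacks C2 (C2–C3), after which the β-silyl cation releases Me3Si+ to regenerate the catalyst and leave the C3 vinyl group. The closest known reaction type is the intramolecular silyl-modified Sakurai (silyl-Prins) condensation of silylated hydroxyalkyl allylsilanes with aldehydes to 2,3-trans-3-vinyltetrahydropyrans, and the step goes beyond it only in using an aryl instead of an alkyl silyl ether as oxygen partner. Ring C closes in a six-membered mode that is endo with respect to O1=C2 and exo with respect to the alkene, through a half-chair fused to ring A. C2 is controlled by the (E)-oxocarbenium geometry, which puts ring B pseudo-equatorial and trans to the C3 substituent, and reversible ionisation of C2–O1 under the catalyst can only reinforce this more stable arrangement. C3 is controlled by C4: the peri 5-OSiMe3 group pushes isobutyl into the pseudo-axial position while the reacting alkene stays equatorial, which gives 3,4-cis, and the (E)-disubstituted alkene permits this because only a hydrogen on the β-carbon faces the axial isobutyl group. The step needs O- over C-attack at ring A and survival of the allylsilane until cyclisation, which the proton-free silyl ether format, the bulky silyl groups next to both free ring-A positions, a trace of hindered pyridine and the low temperature are meant to secure.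

Step 10
Reactants: 24 vinyl flavan
Product: 25 cyclopropyl flavan (2R,3R,4S)-3-cyclopropyl-7-methoxy-4-(2-methylpropyl)-2-[2,4,6-tris(benzyloxy)phenyl]chroman-5-ol
Conditions: Et2Zn, CH2I2, CH2Cl2, 0 °C → rt; aq. NH4Cl
Reagents that add atoms: diiodomethane, ICI
Why: Simmons–Smith cyclopropanation (Furukawa reagent) adds CH2 to the only alkene without touching C2, C3 or C4, and the 5-OH is merely held as a zinc phenoxide that is reprotonated on work-up.

Step 11
Reactants: 25 cyclopropyl flavan
Product: 27 isopropyl tetraol 2-[(2R,3R,4S)-5-hydroxy-7-methoxy-4-(2-methylpropyl)-3-(propan-2-yl)chroman-2-yl]benzene-1,3,5-triol, via cyclopropyl tetraol 26 (not isolated)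
Conditions: H2 (1 atm), Pd/C, EtOAc–MeOH, rt; filter, evaporate; H2 (4 atm), PtO2, AcOH, rt
Reagents that add atoms: none
Why: Palladium-catalysed hydrogenolysis in neutral solvent frees the three ring-B phenols without breaking C2–O1, as is usual for benzylated flavans, and platinum in acetic acid then cleaves the least hindered CH2–CH2 bond of the monosubstituted cyclopropane 26, turning it into isopropyl with no change at C3.

Step 12
Reactants: 27 isopropyl tetraol
Product: 28 dialdehyde (2R,3R,4S)-2-(3-formyl-2,4,6-trihydroxyphenyl)-5-hydroxy-7-methoxy-4-(2-methylpropyl)-3-(propan-2-yl)chroman-6-carbaldehyde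
Conditions: MgCl2, Et3N, (CH2O)n, THF, 65 °C; 1 M HCl
Reagents that add atoms: paraformaldehyde (as formaldehyde), C=O
Why: Casnati–Skattebøl ortho-formylation delivers formaldehyde inside a magnesium phenoxide chelate and oxidises the benzylic alkoxide by hydride transfer to a second formaldehyde, so only carbons next to a free phenol (C6 and C3′) react, C8 between OMe and O1 stays untouched, and any additional attack at C5′ already leads to 30.

Step 13
Reactants: 28 dialdehyde
Product: 30 trialdehyde 5-[(2R,3R,4S)-6-formyl-5-hydroxy-7-methoxy-4-(2-methylpropyl)-3-(propan-2-yl)chroman-2-yl]-2,4,6-trihydroxybenzene-1,3-dicarbaldehyde, via iminium chloride 29 (not isolated)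
Conditions: POCl3, DMF, EtOAc, 0 °C → rt; H2O
Reagents that add atoms: N,N-dimethylformamide, CN(C)C=O; water, O
Why: Vilsmeier–Haack formylation, in which a free phloroglucinol carbaldehyde ring still accepts a second formyl group at its last open position C5′, whereas ring A is now a 2-hydroxy-4,6-dialkoxybenzaldehyde, a class that does not react further with this weak electrophile, so C8 remains C–H.

Step 14
Reactants: 30 trialdehyde
Product: 31 target 5-[(2R,3R,4S)-6-formyl-5,7-dihydroxy-4-(2-methylpropyl)-3-(propan-2-yl)chroman-2-yl]-2,4,6-trihydroxybenzene-1,3-dicarbaldehyde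
Conditions: BCl3 (excess), CH2Cl2, −78 → 0 °C; H2O
Reagents that add atoms: none
Why: Boron trichloride binds the C6 formyl oxygen and the neighbouring 7-OMe oxygen in a six-membered chelate and chloride removes the methyl group (chelation-assisted aryl methyl ether cleavage), while the two formyl groups on ring B disfavour ionisation of C2–O1.

Compound list

1 | 5-methoxybenzene-1,3-diol (5-methoxyresorcinol) | COc1cc(O)cc(O)c1 | starting material
2 | 1-methoxy-3,5-bis(methoxymethoxy)benzene | COCOc1cc(OC)cc(OCOC)c1 | intermediate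
3 | [4-methoxy-2,6-bis(methoxymethoxy)phenyl]lithium | [Li]c1c(OCOC)cc(OC)cc1OCOC | intermediate
4 | 2-[4-methoxy-2,6-bis(methoxymethoxy)phenyl]-4,4,5,5-tetramethyl-1,3,2-dioxaborolane | COCOc1cc(OC)cc(OCOC)c1B1OC(C)(C)C(C)(C)O1 | intermediate
5 | 2,4,6-triisopropylbenzoic acid | CC(C)c1cc(C(C)C)c(C(=O)O)c(C(C)C)c1 | starting material
6 | 1-bromo-3-methylbutane | CC(C)CCBr | starting material
7 | 3-methylbutyl 2,4,6-triisopropylbenzoate | CC(C)CCOC(=O)c1c(C(C)C)cc(C(C)C)cc1C(C)C | intermediate
8 | (1S)-1-lithio-3-methylbutyl 2,4,6-triisopropylbenzoate, present as its (–)-sparteine complex | CC(C)C[C@H]([Li])OC(=O)c1c(C(C)C)cc(C(C)C)cc1C(C)C | intermediate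
9 | lithium boronate complex of 8 with 4, (S) at the O-bearing carbon | CC(C)C[C@H]([B-]1(OC(C)(C)C(C)(C)O1)c1c(OCOC)cc(OC)cc1OCOC)OC(=O)c1c(C(C)C)cc(C(C)C)cc1C(C)C.[Li+] | intermediate
10 | 2-[(1R)-1-[4-methoxy-2,6-bis(methoxymethoxy)phenyl]-3-methylbutyl]-4,4,5,5-tetramethyl-1,3,2-dioxaborolane | CC(C)C[C@@H](B1OC(C)(C)C(C)(C)O1)c1c(OCOC)cc(OC)cc1OCOC | intermediate
11 | vinylmagnesium bromide | C=C[Mg]Br | starting material
12 | bromomagnesium vinyl boronate complex of 10 | CC(C)C[C@@H]([B-]1(C=C)OC(C)(C)C(C)(C)O1)c1c(OCOC)cc(OC)cc1OCOC.[Mg+2].[Br-] | intermediate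
13 | β-iodo boronic ester formed by 1,2-migration, mixture at the new C–B carbon | CC(C)C[C@@H](C(CI)B1OC(C)(C)C(C)(C)O1)c1c(OCOC)cc(OC)cc1OCOC | intermediate
14 | 5-methoxy-1,3-bis(methoxymethoxy)-2-[(3S)-5-methylhex-1-en-3-yl]benzene | CC(C)C[C@@H](C=C)c1c(OCOC)cc(OC)cc1OCOC | intermediate
15 | 5-methoxy-2-[(3S)-5-methylhex-1-en-3-yl]benzene-1,3-diol | CC(C)C[C@@H](C=C)c1c(O)cc(OC)cc1O | intermediate
16 | allyltrimethylsilane | C=CC[Si](C)(C)C | starting material
17 | 5-methoxy-2-[(2E,4S)-6-methyl-1-(trimethylsilyl)hept-2-en-4-yl]benzene-1,3-diol | CC(C)C[C@@H](/C=C/C[Si](C)(C)C)c1c(O)cc(OC)cc1O | intermediate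
18 | 1,3,5-tris(benzyloxy)benzene | c1ccc(COc2cc(OCc3ccccc3)cc(OCc3ccccc3)c2)cc1 | starting material
19 | N,N-dimethyl[2,4,6-tris(benzyloxy)phenyl]methaniminium chloride | C[N+](C)=Cc1c(OCc2ccccc2)cc(OCc2ccccc2)cc1OCc1ccccc1.[Cl-] | intermediate
20 | 2,4,6-tris(benzyloxy)benzaldehyde | O=Cc1c(OCc2ccccc2)cc(OCc2ccccc2)cc1OCc1ccccc1 | intermediate
21 | bis(trimethylsilyl) ether of 17, (2E,4S) | CC(C)C[C@@H](/C=C/C[Si](C)(C)C)c1c(O[Si](C)(C)C)cc(OC)cc1O[Si](C)(C)C | intermediate
22 | (E)-aryloxycarbenium triflate from 21 and 20, O1=C2 formed and allylsilane still intact | CC(C)C[C@@H](/C=C/C[Si](C)(C)C)c1c(O[Si](C)(C)C)cc(OC)cc1/[O+]=C/c1c(OCc2ccccc2)cc(OCc2ccccc2)cc1OCc1ccccc1.[O-]S(=O)(=O)C(F)(F)F | intermediate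
23 | 5-O-trimethylsilyl ether of 24, (2R,3R,4S) | CC(C)C[C@@H]1c2c(cc(OC)cc2O[Si](C)(C)C)O[C@@H](c2c(OCc3ccccc3)cc(OCc3ccccc3)cc2OCc2ccccc2)[C@@H]1C=C | intermediate
24 | (2R,3R,4S)-3-ethenyl-7-methoxy-4-(2-methylpropyl)-2-[2,4,6-tris(benzyloxy)phenyl]chroman-5-ol (2,3-trans, 3,4-cis) | CC(C)C[C@@H]1c2c(cc(OC)cc2O)O[C@@H](c2c(OCc3ccccc3)cc(OCc3ccccc3)cc2OCc2ccccc2)[C@@H]1C=C | intermediate
25 | (2R,3R,4S)-3-cyclopropyl-7-methoxy-4-(2-methylpropyl)-2-[2,4,6-tris(benzyloxy)phenyl]chroman-5-ol | CC(C)C[C@@H]1c2c(cc(OC)cc2O)O[C@@H](c2c(OCc3ccccc3)cc(OCc3ccccc3)cc2OCc2ccccc2)[C@@H]1C1CC1 | intermediate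
26 | 2-[(2R,3R,4S)-3-cyclopropyl-5-hydroxy-7-methoxy-4-(2-methylpropyl)chroman-2-yl]benzene-1,3,5-triol | CC(C)C[C@@H]1c2c(cc(OC)cc2O)O[C@@H](c2c(O)cc(O)cc2O)[C@@H]1C1CC1 | intermediate
27 | 2-[(2R,3R,4S)-5-hydroxy-7-methoxy-4-(2-methylpropyl)-3-(propan-2-yl)chroman-2-yl]benzene-1,3,5-triol | CC(C)C[C@@H]1c2c(cc(OC)cc2O)O[C@@H](c2c(O)cc(O)cc2O)[C@@H]1C(C)C | intermediate
28 | (2R,3R,4S)-2-(3-formyl-2,4,6-trihydroxyphenyl)-5-hydroxy-7-methoxy-4-(2-methylpropyl)-3-(propan-2-yl)chroman-6-carbaldehyde | CC(C)C[C@@H]1c2c(cc(OC)c(C=O)c2O)O[C@@H](c2c(O)cc(O)c(C=O)c2O)[C@@H]1C(C)C | intermediate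
29 | C5′ dimethyliminium chloride of 28 | CC(C)C[C@@H]1c2c(cc(OC)c(C=O)c2O)O[C@@H](c2c(O)c(C=[N+](C)C)c(O)c(C=O)c2O)[C@@H]1C(C)C.[Cl-] | intermediate
30 | 5-[(2R,3R,4S)-6-formyl-5-hydroxy-7-methoxy-4-(2-methylpropyl)-3-(propan-2-yl)chroman-2-yl]-2,4,6-trihydroxybenzene-1,3-dicarbaldehyde | CC(C)C[C@@H]1c2c(cc(OC)c(C=O)c2O)O[C@@H](c2c(O)c(C=O)c(O)c(C=O)c2O)[C@@H]1C(C)C | intermediate
31 | 5-[(2R,3R,4S)-6-formyl-5,7-dihydroxy-4-(2-methylpropyl)-3-(propan-2-yl)chroman-2-yl]-2,4,6-trihydroxybenzene-1,3-dicarbaldehyde (CNP0328914.1) | CC(C)C[C@@H]1c2c(cc(O)c(C=O)c2O)O[C@@H](c2c(O)c(C=O)c(O)c(C=O)c2O)[C@@H]1C(C)C | target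

Total step count: 14. Longest linear sequence: 12 steps (1, 2, 4–7, 9–14).

Steps most likely to fail

**Step 9.**
- What may go wrong: carbon attack of the electron-rich ring A on the activated aldehyde, protodesilylation of the allylsilane by adventitious acid, failure of the weakly nucleophilic aryl silyl ether to engage the hindered aldehyde, or poor facial selectivity at C3.
- Fallback: it sets out from 17, comes back at 24, and makes the two bonds one after the other by known reactions.
- Both phenols are silylated (TBSCl, imidazole, DMF) to the bis(tert-butyldimethylsilyl) ether F1.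
- An intermolecular Hosomi–Sakurai allylation of 20 (BF3·OEt2, CH2Cl2, −78 °C) forms C2–C3 with allyl transposition and gives the homoallylic alcohol F2. C3 is set there by 1,2-induction from C4, and the carbinol configuration does not matter.
- TBAF in THF liberates the triol F3.
- Catalytic PPTS in CH2Cl2 ionises the ring-B-stabilised benzylic alcohol, so that a phenol closes O1–C2 under thermodynamic control (acid-catalysed flavan cyclodehydration) to 24.

**Step 12.**
- What may go wrong: opening of ring C through a ring-B quinone methide under the warm basic conditions, with erosion of C2 and C3, and methylene bridging between the free phloroglucinol rings by formaldehyde.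
- Fallback: it sets out from 27 and comes back at 30, by-passing 28 and step 13.
- The formaldehyde redox process in base is replaced by a titanium-templated Rieche formylation (Cl2CHOMe, TiCl4, CH2Cl2, −78 → 0 °C; aqueous acid).
- The electrophile is delivered from titanium-bound phenoxides at low temperature under acidic conditions. All three carbons next to a free phenol are formylated in one operation, and the reagent is limited to three equivalents to spare C8.

**Step 11.**
- What may go wrong: sluggish or unselective cleavage of the hindered cyclopropane, over-reduction of the phloroglucinol ring, or hydrogenolysis of C2–O1 in acetic acid.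
- Fallback: it sets out from 24, comes back at 27, and avoids both the cyclopropane (step 10) and platinum.
- The 5-OH is benzylated (BnBr, K2CO3, DMF) to the tetrabenzyl ether F4, which blocks phenol oxypalladation.
- Wacker–Tsuji oxidation (PdCl2, CuCl, O2, DMF–H2O) gives the 3-acetyl flavan F5.
- Petasis methylenation (Cp2TiMe2, toluene, 70 °C) is non-basic, so it avoids epimerisation and β-elimination of O1. It gives the 3-isopropenyl flavan F6.
- H2 over Pd/C in EtOAc–MeOH saturates the alkene and removes all four benzyl groups to give 27.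

Further compounds

F1 | step 9 | bis(tert-butyldimethylsilyl) ether of 17, (2E,4S) | CC(C)C[C@@H](/C=C/C[Si](C)(C)C)c1c(O[Si](C)(C)C(C)(C)C)cc(OC)cc1O[Si](C)(C)C(C)(C)C
F2 | step 9 | homoallylic alcohol with C2–C3 formed, C3 and C4 as in 24, carbinol carbon undefined, phenols as TBS ethers | CC(C)C[C@@H]([C@@H](C=C)C(O)c1c(OCc2ccccc2)cc(OCc2ccccc2)cc1OCc1ccccc1)c1c(O[Si](C)(C)C(C)(C)C)cc(OC)cc1O[Si](C)(C)C(C)(C)C
F3 | step 9 | desilylated triol of F2 | CC(C)C[C@@H]([C@@H](C=C)C(O)c1c(OCc2ccccc2)cc(OCc2ccccc2)cc1OCc1ccccc1)c1c(O)cc(OC)cc1O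
F0 | step 12 | none | none
F4 | step 11 | (2R,3R,4S)-5-benzyloxy-3-ethenyl-7-methoxy-4-(2-methylpropyl)-2-[2,4,6-tris(benzyloxy)phenyl]chroman | CC(C)C[C@@H]1c2c(cc(OC)cc2OCc2ccccc2)O[C@@H](c2c(OCc3ccccc3)cc(OCc3ccccc3)cc2OCc2ccccc2)[C@@H]1C=C
F5 | step 11 | (2R,3R,4S)-3-acetyl analogue of F4 | CC(C)C[C@@H]1c2c(cc(OC)cc2OCc2ccccc2)O[C@@H](c2c(OCc3ccccc3)cc(OCc3ccccc3)cc2OCc2ccccc2)[C@@H]1C(C)=O
F6 | step 11 | 3-(prop-1-en-2-yl) analogue of F4, same spatial arrangement, descriptors (2R,3S,4S) | CC(C)C[C@@H]1c2c(cc(OC)cc2OCc2ccccc2)O[C@@H](c2c(OCc3ccccc3)cc(OCc3ccccc3)cc2OCc2ccccc2)[C@@H]1C(C)=C
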